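**Target:** CNP0269915.2 (34), epicatechin 3‑O‑gallate‑(4β→8)‑epicatechin 3‑O‑gallate‑(4β→8)‑catechin. Units are called U (upper), M (middle) and T (terminal).

## The problem

- Compound 34 is a linear B‑type trimer of three 2‑arylchroman‑3‑ol units. U and M are (−)‑epicatechin 3‑O‑gallates, T is (+)‑catechin, and the units are joined by two C4–C8 bonds that are both β (trans to the C3 oxygen).
- Of the eight stereocentres, C2/C3 of U and T can be taken from (−)‑epicatechin 1 and (+)‑catechin 27. Each C4 centre can be set by its C3 neighbour, because a nucleophile adds to a flavan C4 cation anti to the C3 oxygen. C2/C3 of M is the one pair that has to be made.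
- The usual union (arene plus C4 cation) does not decide which position of the arene reacts. A chain‑internal unit has C6 and C8 open, so the U–M bond is the regiochemical problem. The terminal bond goes to C8 of a monomeric catechin, where the preference is established.
- The 4‑arylflavan bonds are cleaved by acid (retro‑Friedel–Crafts). With free phenols, C2 epimerises and the rings oxidise in base, and the gallates are base‑labile. All phenols therefore stay benzyl ethers to the end and hydrogenolysis comes last.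
- Ring A of M is a phloroglucinol in which C8 carries C4 of U and is flanked by O1 (on C8a) and O7, with O5 para. This is the pattern formed when a 3‑oxygenated vinylketene is joined to a ynol ether whose carbon terminus bears U.
- In that ring synthesis the ketene oxygen emerges as the only free hydroxyl (O1). It is the handle needed to build ring C of M at the one free ortho carbon (C4a).

## Retrosynthesis

**34 back to 30 (protecting groups).** The nineteen O–benzyl bonds of 33 are cut last. The gallate on U is disconnected to 32 and acid 22, because the C3 oxygen of U must pass through organolithium and peroxide chemistry as a silyl ether. The O7 silyl ether that the ring synthesis leaves is exchanged for benzyl (31 to 32) once the last C–C bond is in place, so that fluoride never meets a C4 leaving group.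

**30 to 26 + 29.** The C4(M)–C8(T) bond is cut as a flavan C4 cation plus penta‑O‑benzylcatechin 29. The C3 gallate of 26 shields the α face, so 4β follows, and the nucleophile is a monomer with the known C8 preference. Joining T before ring C of M exists was weighed: it needs a quinone methide carrying a doubly ortho‑substituted aryl group on the reacting carbon and three stereocentres from one intermolecular step. Cutting here leaves a dimer and a two‑step catechin ether.

**26 to 19 + 23.** O1–C2 and C3–C4 of ring C of M are cut together as a formal [4+2]. The formyl carbon of 19 becomes C4 and keeps its oxidation level as a methoxy leaving group, so no reduction and re‑oxidation is needed. The (Z)‑enol gallate 23 supplies C2, C3, ring B and the gallate of M, and its geometry becomes the 2,3‑cis relationship. A silicon placeholder for O3 was set aside because the adduct would be a 2‑silylethyl aryl ether, which fluoride fragments. The forward step must control which alkene carbon attacks and which face.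

**19 to 18.** One C–C bond to the only free ortho position of the phenol.

**18 to 10 + 14 (key).** C8–C8a and C6–C7 of ring A of M are cut (C4a–C8a is re‑formed in the cascade), giving siloxyalkyne 10 on C4 of U and cyclobutenone 14. No Friedel–Crafts reaction on a ring with two open positions is involved, and the three oxygens arrive as free OH, silyl ether and benzyl ether.

**10 to 1.** The ynol silyl ether comes from terminal alkyne 8 (acetylide oxidation), 8 from silylalkyne 7, and 7 from C4 ether 4 and alkynylborate 6 (made from 5). Compound 4 comes from epicatechin 1 through 2 and 3; all three stereocentres of U are either native or set by C3.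

**Small pieces.** 14 comes from dione 13, enol ether 12 and ethoxyacetylene 11. 23 comes from alkyne 21 (from aldehyde 20) and acid 22. 29 comes from catechin 27 through 28.

## Roads not taken

**Alternative 1:** the cut is C4a–C8a of U, so ring A of the upper unit is built. Mg(OMe)2 would fold a 3,5‑dioxo ester chain by Claisen closure and aromatisation to phloroglucinol A1.
- Merits: the U–M bond exists before the ring, so its regiochemistry is also fixed by construction. The new ring is symmetric, so no oxygens need telling apart, and the reagents are cheap and robust. In these respects it is as good as or better than the chosen plan.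
- Weak points: U then has to be made open‑chain. C2, C3 and C4 must be set on an acyclic chain that already carries the bulky M aryl group. Ring C must still be closed by displacement at an electron‑rich benzylic C2, where ionisation erodes the 2,3‑cis outcome. The tri‑phenol needs reprotection.
- Against this the chosen plan sets that U comes intact from 1 and the key step creates no stereocentre.

**Alternative 2:** the cut is C4–C4a of M. BF3·OEt2 would ionise a C4 methyl ether, the C3 gallate would bridge the cation, and a tethered 3,5‑bis(benzyloxy)phenyl ether would close anti to it to give dimer A2.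
- Merits: the M–T bond is fixed before cyclisation and 3,4‑trans is enforced intramolecularly. For this bond it is better than step 18 of the chosen route, which relies on the C8 preference of catechin.
- Weak points: A2 has C6 and C8 of M and C6 of T open, so U would be attached by an intermolecular cation coupling with exactly the ambiguity the target poses. The acyclic precursor needs a configurationally defined C2 aryl ether next to an ester.
- Against this the chosen plan sets that the chain‑internal bond is the one fixed by construction and the easy terminal bond is the one left to classical coupling.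

**Alternative 3:** the cut is C2=C3 of U. The second‑generation Grubbs catalyst would close an α‑aryloxystyrene onto a C4 vinyl group to give flav‑2‑ene A3.
- Merits: the step is catalytic and neutral, suits the acid‑labile bond, and is convergent with the U–M bond already present. It needs no strained ketene precursor and no sensitive alkyne, which the chosen plan cannot claim.
- Weak points: electron‑rich 1,1‑disubstituted enol ethers are poor metathesis partners. Hydroboration of A3 adds H and B to the same face anti to the C4 aryl group, which gives the 2,3‑trans‑3,4‑trans pattern, the C2 epimer of an epicatechin unit. Anti addition by epoxidation and hydride opening has no secure control at C2. The C4 diarylmethine must first be made enantioselectively.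
- Against this the chosen plan sets that all three stereocentres of U come from 1.

Key step: step 11

Assumption: the matched enantiomer of the phosphoric acid in step 15 cannot be predicted for this substrate; the acid used is whichever proves to be the matched one.

## Route

Step 1
Reactants: 1 (−)-epicatechin
Product: 2 5,7,3',4'-tetra-O-benzyl-(−)-epicatechin
Conditions: BnBr, K2CO3, DMF, 0 °C → rt
Reagents that add atoms: benzyl bromide, BrCc1ccccc1
Why: Williamson etherification; carbonate deprotonates only the four phenols, so the C3 hydroxyl stays free and C2 is not epimerised.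

Step 2
Reactants: 2 5,7,3',4'-tetra-O-benzyl-(−)-epicatechin
Product: 3 4β-(2-ethoxyethoxy)-5,7,3',4'-tetra-O-benzylepicatechin
Conditions: DDQ, HOCH2CH2OEt, CH2Cl2, rt
Reagents that add atoms: 2-ethoxyethanol, CCOCCO
Why: DDQ benzylic oxidation of a flavan; hydride abstraction at C4 is assisted by the 5,7-dialkoxy ring A and the alcohol traps the cation anti to the C3 hydroxyl, giving the 3,4-trans (4β) ether.

Step 3
Reactants: 3 4β-(2-ethoxyethoxy)-5,7,3',4'-tetra-O-benzylepicatechin
Product: 4 4β-(2-ethoxyethoxy)-5,7,3',4'-tetra-O-benzyl-3-O-TBS-epicatechin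
Conditions: TBSCl, imidazole, DMF, 40 °C
Reagents that add atoms: tert-butyldimethylsilyl chloride, CC(C)(C)[Si](C)(C)Cl
Why: silylation of the axial C3 alcohol under non-acidic conditions that leave the acid-labile C4 ether untouched.

Step 4
Reactants: 5 trimethylsilylacetylene
Product: 6 potassium (trimethylsilylethynyl)trifluoroborate
Conditions: n-BuLi, THF, −78 °C; B(OMe)3, −78 → −20 °C; KHF2, H2O
Reagents that add atoms: trimethyl borate, COB(OC)OC; potassium hydrogen difluoride, [K+].F[H-]F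
Why: lithiation of the terminal alkyne, borylation and fluoride exchange, the standard preparation of potassium alkynyltrifluoroborates.

Step 5
Reactants: 4 4β-(2-ethoxyethoxy)-5,7,3',4'-tetra-O-benzyl-3-O-TBS-epicatechin; 6 potassium (trimethylsilylethynyl)trifluoroborate
Product: 7 4β-[(trimethylsilyl)ethynyl]-5,7,3',4'-tetra-O-benzyl-3-O-TBS-epicatechin
Conditions: BF3·OEt2, MeCN/CH2Cl2, −40 → 0 °C
Reagents that add atoms: none
Why: BF3 ionises the C4 ether to the ring-A-stabilised cation and turns the trifluoroborate into an alkynyldifluoroborane that transfers its alkynyl group (addition of organotrifluoroborates to benzylic and oxocarbenium ions); attack anti to the axial C3 silyloxy group sets the 4β (3,4-trans) centre, as with other carbon nucleophiles at flavan C4.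

Step 6
Reactants: 7 4β-[(trimethylsilyl)ethynyl]-5,7,3',4'-tetra-O-benzyl-3-O-TBS-epicatechin
Product: 8 4β-ethynyl-5,7,3',4'-tetra-O-benzyl-3-O-TBS-epicatechin
Conditions: K2CO3, MeOH/THF, rt
Reagents that add atoms: none
Why: methanolysis of the C(sp)–Si bond; silyl and benzyl ethers are inert.

Step 7
Reactants: 8 4β-ethynyl-5,7,3',4'-tetra-O-benzyl-3-O-TBS-epicatechin
Product: 10 4β-[(triisopropylsilyloxy)ethynyl]-5,7,3',4'-tetra-O-benzyl-3-O-TBS-epicatechin, via lithium ynolate 9 (not isolated)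
Conditions: n-BuLi, THF, −78 °C; LiOOt-Bu (t-BuOOH, LiN(SiMe3)2), −78 → 0 °C; i-Pr3SiOTf, −78 → 0 °C
Reagents that add atoms: tert-butyl hydroperoxide, CC(C)(C)OO; triisopropylsilyl trifluoromethanesulfonate, CC(C)[Si](C(C)C)(C(C)C)OS(=O)(=O)C(F)(F)F
Why: oxidation of a lithium acetylide by lithium tert-butylperoxide gives the ynolate, and the bulky silyl triflate silylates it on oxygen (the standard route to triisopropylsiloxyalkynes); one equivalent of n-BuLi removes only the acetylenic proton.

Step 8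
Reactants: 11 ethoxyacetylene
Product: 12 3-ethoxycyclobut-2-en-1-one
Conditions: CH2=C=O (gas), CH2Cl2, 0 °C
Reagents that add atoms: ketene, C=C=O
Why: [2+2] cycloaddition of ketene with an alkoxyalkyne; the unsubstituted alkyne carbon bonds to the ketene carbonyl carbon.

Step 9
Reactants: 12 3-ethoxycyclobut-2-en-1-one
Product: 13 cyclobutane-1,3-dione
Conditions: HCl (2 M aq), 0 °C → rt
Reagents that add atoms: water, O
Why: acid hydrolysis of a vinylogous ester.

Step 10
Reactants: 13 cyclobutane-1,3-dione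
Product: 14 3-(benzyloxy)cyclobut-2-en-1-one
Conditions: BnOH, PPh3, DIAD, THF, 0 °C → rt
Reagents that add atoms: benzyl alcohol, OCc1ccccc1
Why: Mitsunobu O-alkylation of the strongly acidic enol of a 1,3-dione; neutral conditions avoid opening of the strained ring by alkoxide.

Step 11
Reactants: 10 4β-[(triisopropylsilyloxy)ethynyl]-5,7,3',4'-tetra-O-benzyl-3-O-TBS-epicatechin; 14 3-(benzyloxy)cyclobut-2-en-1-one
Product: 18 2-(5,7,3',4'-tetra-O-benzyl-3-O-TBS-epicatechin-4β-yl)-5-benzyloxy-3-(triisopropylsilyloxy)phenol, via (1-benzyloxyvinyl)ketene 15 (not isolated), via vinylcyclobutenone adduct 16 (not isolated), via dienylketene 17 (not isolated)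
Conditions: PhMe, 80 → 110 °C
Reagents that add atoms: none
Why: Danheiser benzannulation. Heat opens 14 by 4π electrocyclic ring opening to ketene 15; the siloxyalkyne adds to the ketene C=C in a [2+2] in which its nucleophilic carbon (the one carrying C4 of U, remote from oxygen) bonds to the ketene carbonyl carbon, giving 16. A second 4π opening gives dienylketene 17, which closes by thermal 6π electrocyclisation (C4a–C8a) to a cyclohexadienone that tautomerises to the phenol. The closest known reaction is the benzannulation of cyclobutenones with triisopropylsiloxyalkynes to resorcinol monosilyl ethers; the 3-alkoxy group of 14 supplies the third oxygen. Ring A of M is therefore closed by a pericyclic cascade and not by substitution on an existing arene. No stereocentre is formed, and C4 of U is a spectator with no acidic or leaving group under neutral thermolysis. The selectivity needed is the orientation of the [2+2], and the polarity of the ynol ether secures it: the carbon bearing U ends ortho to the new hydroxyl (C8), the silyloxy carbon becomes C7 and the benzyloxy carbon C5, so only O1 is free.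

Step 12
Reactants: 18 2-(5,7,3',4'-tetra-O-benzyl-3-O-TBS-epicatechin-4β-yl)-5-benzyloxy-3-(triisopropylsilyloxy)phenol
Product: 19 6-benzyloxy-2-hydroxy-3-(5,7,3',4'-tetra-O-benzyl-3-O-TBS-epicatechin-4β-yl)-4-(triisopropylsilyloxy)benzaldehyde
Conditions: MgCl2, Et3N, (CH2O)n, THF, reflux
Reagents that add atoms: formaldehyde (as paraformaldehyde), C=O
Why: magnesium-mediated ortho-formylation (Casnati–Skattebøl); the magnesium phenoxide delivers formaldehyde to the only free ortho position and a second formaldehyde oxidises the benzylic alkoxide; no acid is present, so the silyl ethers and the 4-arylflavan bond survive.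

Step 13
Reactants: 20 3,4-bis(benzyloxy)benzaldehyde
Product: 21 1,2-bis(benzyloxy)-4-ethynylbenzene
Conditions: MeC(O)C(N2)P(O)(OMe)2, K2CO3, MeOH, rt
Reagents that add atoms: dimethyl (1-diazo-2-oxopropyl)phosphonate, CC(=O)C(=[N+]=[N-])P(=O)(OC)OC
Why: Ohira–Bestmann (Seyferth–Gilbert) homologation of an aromatic aldehyde.

Step 14
Reactants: 21 1,2-bis(benzyloxy)-4-ethynylbenzene; 22 3,4,5-tris(benzyloxy)benzoic acid
Product: 23 (Z)-2-[3,4-bis(benzyloxy)phenyl]ethenyl 3,4,5-tris(benzyloxy)benzoate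
Conditions: Ru(η3-CH2CMeCH2)2(Ph2P(CH2)4PPh2) (2 mol %), PhMe, 65 °C
Reagents that add atoms: none
Why: ruthenium-catalysed anti-Markovnikov addition of a carboxylic acid to a terminal alkyne through a vinylidene complex, which gives the (Z)-enol ester.

Step 15
Reactants: 19 6-benzyloxy-2-hydroxy-3-(5,7,3',4'-tetra-O-benzyl-3-O-TBS-epicatechin-4β-yl)-4-(triisopropylsilyloxy)benzaldehyde; 23 (Z)-2-[3,4-bis(benzyloxy)phenyl]ethenyl 3,4,5-tris(benzyloxy)benzoate
Product: 26 5,7,3',4'-tetra-O-benzyl-3-O-TBS-epicatechin-(4β→8)-[5,3',4'-tri-O-benzyl-4-methoxy-7-O-TIPS-epicatechin 3-O-(3,4,5-tri-O-benzylgallate)] (lower ring C 2,3-cis; C4 epimers), via dimethyl acetal 24 (not isolated), via methoxy-o-quinone methide 25 (not isolated)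
Conditions: HC(OMe)3, TRIP (10 mol %; antipode chosen for 2R,3R in M), 4 Å MS, CH2Cl2, 0 °C → rt
Reagents that add atoms: trimethyl orthoformate, COC(OC)OC
Why: Proposed new method: the acid turns 19 into acetal 24, which loses methanol to the methoxy-o-quinone methide 25 (protonated, an aryl(methoxy)carbenium ion); the alkene of 23 should attack it with the carbon that bears the acyloxy group, because this puts the charge on the benzylic carbon next to the 4-benzyloxyphenyl ring (far better stabilised than an acyloxycarbenium ion, and bridged by the gallate carbonyl), and the phenol oxygen then closes O1–C2 on the face from which C4 arrived, so the Z-alkene becomes the 2,3-cis pair. The closest known reactions are the acid-catalysed three-component synthesis of 4-alkoxychromans from salicylaldehydes, orthoformates and electron-rich alkenes and the chiral-phosphoric-acid-catalysed [4+2] of o-quinone methides with styrenes; an enol ester has not been shown as the 2π partner. The absolute configuration at C2/C3 is to be set by the chiral phosphate ion-paired at O1 together with the neighbouring upper unit; the facial isomers are separable diastereomers, and the C4 mixture is erased in step 18. TRIP is 3,3'-bis(2,4,6-triisopropylphenyl)-1,1'-binaphthyl-2,2'-diyl hydrogen phosphate.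

Step 16
Reactants: 27 (+)-catechin
Product: 28 5,7,3',4'-tetra-O-benzyl-(+)-catechin
Conditions: BnBr, K2CO3, DMF, 0 °C → rt
Reagents that add atoms: benzyl bromide, BrCc1ccccc1
Why: Williamson etherification of the four phenols, as in step 1.

Step 17
Reactants: 28 5,7,3',4'-tetra-O-benzyl-(+)-catechin
Product: 29 3,5,7,3',4'-penta-O-benzyl-(+)-catechin
Conditions: NaH, BnBr, Bu4NI (cat.), DMF, 0 °C → rt
Reagents that add atoms: benzyl bromide, BrCc1ccccc1
Why: Williamson etherification of the secondary alcohol; with no free phenol left, C2 cannot epimerise through a quinone methide.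

Step 18
Reactants: 26 5,7,3',4'-tetra-O-benzyl-3-O-TBS-epicatechin-(4β→8)-[5,3',4'-tri-O-benzyl-4-methoxy-7-O-TIPS-epicatechin 3-O-(3,4,5-tri-O-benzylgallate)]; 29 3,5,7,3',4'-penta-O-benzyl-(+)-catechin
Product: 30 5,7,3',4'-tetra-O-benzyl-3-O-TBS-epicatechin-(4β→8)-[5,3',4'-tri-O-benzyl-7-O-TIPS-epicatechin 3-O-(tri-O-benzylgallate)]-(4β→8)-penta-O-benzylcatechin
Conditions: TMSOTf, CH2Cl2, −78 → −40 °C
Reagents that add atoms: none
Why: Lewis-acid-promoted interflavan coupling (flavan C4 cation plus flavan nucleophile, a Friedel–Crafts alkylation); the C3 gallate carbonyl shields the α-face so catechin adds 3,4-trans (4β), both C4 epimers of 26 give the same cation, and benzylated catechin used in excess reacts at C8.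

Step 19
Reactants: 30 5,7,3',4'-tetra-O-benzyl-3-O-TBS-epicatechin-(4β→8)-[5,3',4'-tri-O-benzyl-7-O-TIPS-epicatechin 3-O-(tri-O-benzylgallate)]-(4β→8)-penta-O-benzylcatechin
Product: 31 5,7,3',4'-tetra-O-benzylepicatechin-(4β→8)-[5,3',4'-tri-O-benzylepicatechin 3-O-(tri-O-benzylgallate)]-(4β→8)-penta-O-benzylcatechin (free 3-OH on the upper unit and free 7-OH on the middle unit)
Conditions: Bu4NF, THF, 0 °C → rt
Reagents that add atoms: none
Why: fluoride cleavage of the aryl TIPS and alkyl TBS ethers; no C4 leaving group remains, and the hindered secondary aryl ester should tolerate fluoride at room temperature.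

Step 20
Reactants: 31 5,7,3',4'-tetra-O-benzylepicatechin-(4β→8)-[5,3',4'-tri-O-benzylepicatechin 3-O-(tri-O-benzylgallate)]-(4β→8)-penta-O-benzylcatechin
Product: 32 5,7,3',4'-tetra-O-benzylepicatechin-(4β→8)-[5,7,3',4'-tetra-O-benzylepicatechin 3-O-(tri-O-benzylgallate)]-(4β→8)-penta-O-benzylcatechin (free 3-OH on the upper unit)
Conditions: BnBr, K2CO3, DMF, rt
Reagents that add atoms: benzyl bromide, BrCc1ccccc1
Why: Williamson etherification; carbonate alkylates the phenol and leaves the secondary alcohol and the ester alone.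

Step 21
Reactants: 32 5,7,3',4'-tetra-O-benzylepicatechin-(4β→8)-[5,7,3',4'-tetra-O-benzylepicatechin 3-O-(tri-O-benzylgallate)]-(4β→8)-penta-O-benzylcatechin; 22 3,4,5-tris(benzyloxy)benzoic acid
Product: 33 [5,7,3',4'-tetra-O-benzylepicatechin 3-O-(tri-O-benzylgallate)]-(4β→8)-[5,7,3',4'-tetra-O-benzylepicatechin 3-O-(tri-O-benzylgallate)]-(4β→8)-penta-O-benzylcatechin
Conditions: DCC, DMAP, CH2Cl2, rt
Reagents that add atoms: none
Why: Steglich esterification of the only free hydroxyl; acylation occurs with retention at C3.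

Step 22
Reactants: 33 [5,7,3',4'-tetra-O-benzylepicatechin 3-O-(tri-O-benzylgallate)]-(4β→8)-[5,7,3',4'-tetra-O-benzylepicatechin 3-O-(tri-O-benzylgallate)]-(4β→8)-penta-O-benzylcatechin
Product: 34 epicatechin 3-O-gallate-(4β→8)-epicatechin 3-O-gallate-(4β→8)-catechin
Conditions: H2 (1 atm), Pd(OH)2/C, THF/MeOH/H2O, rt
Reagents that add atoms: none
Why: hydrogenolysis of all nineteen benzyl ethers under neutral conditions, which spares the esters, the chroman C2–O bonds and the interflavan bonds.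

## Compound list

1 | (−)-epicatechin | O[C@@H]1Cc2c(O)cc(O)cc2O[C@@H]1c1ccc(O)c(O)c1 | starting material
2 | 5,7,3',4'-tetra-O-benzyl-(−)-epicatechin | O[C@@H]1Cc2c(OCc9ccccc9)cc(OCc9ccccc9)cc2O[C@@H]1c1ccc(OCc9ccccc9)c(OCc9ccccc9)c1 | intermediate
3 | 4β-(2-ethoxyethoxy)-5,7,3',4'-tetra-O-benzylepicatechin | CCOCCO[C@H]1c2c(OCc9ccccc9)cc(OCc9ccccc9)cc2O[C@H](c2ccc(OCc9ccccc9)c(OCc9ccccc9)c2)[C@@H]1O | intermediate
4 | 4β-(2-ethoxyethoxy)-5,7,3',4'-tetra-O-benzyl-3-O-TBS-epicatechin | CCOCCO[C@H]1c2c(OCc9ccccc9)cc(OCc9ccccc9)cc2O[C@H](c2ccc(OCc9ccccc9)c(OCc9ccccc9)c2)[C@@H]1O[Si](C)(C)C(C)(C)C | intermediate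
5 | trimethylsilylacetylene | C#C[Si](C)(C)C | starting material
6 | potassium (trimethylsilylethynyl)trifluoroborate | [K+].C[Si](C)(C)C#C[B-](F)(F)F | intermediate
7 | 4β-[(trimethylsilyl)ethynyl]-5,7,3',4'-tetra-O-benzyl-3-O-TBS-epicatechin | C[Si](C)(C)C#C[C@H]1c2c(OCc9ccccc9)cc(OCc9ccccc9)cc2O[C@H](c2ccc(OCc9ccccc9)c(OCc9ccccc9)c2)[C@@H]1O[Si](C)(C)C(C)(C)C | intermediate
8 | 4β-ethynyl-5,7,3',4'-tetra-O-benzyl-3-O-TBS-epicatechin | C#C[C@H]1c2c(OCc9ccccc9)cc(OCc9ccccc9)cc2O[C@H](c2ccc(OCc9ccccc9)c(OCc9ccccc9)c2)[C@@H]1O[Si](C)(C)C(C)(C)C | intermediate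
9 | lithium ynolate of 8 (lithium 2-(flavan-4β-yl)ethynolate; not isolated) | [Li+].[O-]C#C[C@H]1c2c(OCc9ccccc9)cc(OCc9ccccc9)cc2O[C@H](c2ccc(OCc9ccccc9)c(OCc9ccccc9)c2)[C@@H]1O[Si](C)(C)C(C)(C)C | intermediate
10 | 4β-[(triisopropylsilyloxy)ethynyl]-5,7,3',4'-tetra-O-benzyl-3-O-TBS-epicatechin | CC(C)[Si](C(C)C)(C(C)C)OC#C[C@H]1c2c(OCc9ccccc9)cc(OCc9ccccc9)cc2O[C@H](c2ccc(OCc9ccccc9)c(OCc9ccccc9)c2)[C@@H]1O[Si](C)(C)C(C)(C)C | intermediate
11 | ethoxyacetylene | CCOC#C | starting material
12 | 3-ethoxycyclobut-2-en-1-one | CCOC1=CC(=O)C1 | intermediate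
13 | cyclobutane-1,3-dione | O=C1CC(=O)C1 | intermediate
14 | 3-(benzyloxy)cyclobut-2-en-1-one | O=C1C=C(OCc2ccccc2)C1 | intermediate
15 | 3-(benzyloxy)buta-1,3-dien-1-one, the (1-benzyloxyvinyl)ketene (not isolated) | C=C(OCc1ccccc1)C=C=O | intermediate
16 | 4-[1-(benzyloxy)vinyl]-2-(5,7,3',4'-tetra-O-benzyl-3-O-TBS-epicatechin-4β-yl)-3-(triisopropylsilyloxy)cyclobut-2-en-1-one (ring C4 unassigned; not isolated) | O=C1C(C(=C)OCc9ccccc9)C(O[Si](C(C)C)(C(C)C)C(C)C)=C1[C@H]1c2c(OCc9ccccc9)cc(OCc9ccccc9)cc2O[C@H](c2ccc(OCc9ccccc9)c(OCc9ccccc9)c2)[C@@H]1O[Si](C)(C)C(C)(C)C | intermediate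
17 | (3E)-5-(benzyloxy)-2-(5,7,3',4'-tetra-O-benzyl-3-O-TBS-epicatechin-4β-yl)-3-(triisopropylsilyloxy)hexa-1,3,5-trien-1-one (not isolated) | O=C=C([C@H]1c2c(OCc9ccccc9)cc(OCc9ccccc9)cc2O[C@H](c2ccc(OCc9ccccc9)c(OCc9ccccc9)c2)[C@@H]1O[Si](C)(C)C(C)(C)C)/C(O[Si](C(C)C)(C(C)C)C(C)C)=C\C(=C)OCc9ccccc9 | intermediate
18 | 2-(5,7,3',4'-tetra-O-benzyl-3-O-TBS-epicatechin-4β-yl)-5-benzyloxy-3-(triisopropylsilyloxy)phenol | Oc1cc(OCc9ccccc9)cc(O[Si](C(C)C)(C(C)C)C(C)C)c1[C@H]1c2c(OCc9ccccc9)cc(OCc9ccccc9)cc2O[C@H](c2ccc(OCc9ccccc9)c(OCc9ccccc9)c2)[C@@H]1O[Si](C)(C)C(C)(C)C | intermediate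
19 | 6-benzyloxy-2-hydroxy-3-(5,7,3',4'-tetra-O-benzyl-3-O-TBS-epicatechin-4β-yl)-4-(triisopropylsilyloxy)benzaldehyde | O=Cc1c(OCc9ccccc9)cc(O[Si](C(C)C)(C(C)C)C(C)C)c(c1O)[C@H]1c2c(OCc9ccccc9)cc(OCc9ccccc9)cc2O[C@H](c2ccc(OCc9ccccc9)c(OCc9ccccc9)c2)[C@@H]1O[Si](C)(C)C(C)(C)C | intermediate
20 | 3,4-bis(benzyloxy)benzaldehyde | O=Cc1ccc(OCc2ccccc2)c(OCc2ccccc2)c1 | starting material
21 | 1,2-bis(benzyloxy)-4-ethynylbenzene | C#Cc1ccc(OCc2ccccc2)c(OCc2ccccc2)c1 | intermediate
22 | 3,4,5-tris(benzyloxy)benzoic acid | OC(=O)c1cc(OCc2ccccc2)c(OCc2ccccc2)c(OCc2ccccc2)c1 | starting material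
23 | (Z)-2-[3,4-bis(benzyloxy)phenyl]ethenyl 3,4,5-tris(benzyloxy)benzoate | O=C(O/C=C\c1ccc(OCc2ccccc2)c(OCc2ccccc2)c1)c1cc(OCc2ccccc2)c(OCc2ccccc2)c(OCc2ccccc2)c1 | intermediate
24 | dimethyl acetal of 19 (not isolated) | COC(OC)c1c(OCc9ccccc9)cc(O[Si](C(C)C)(C(C)C)C(C)C)c(c1O)[C@H]1c2c(OCc9ccccc9)cc(OCc9ccccc9)cc2O[C@H](c2ccc(OCc9ccccc9)c(OCc9ccccc9)c2)[C@@H]1O[Si](C)(C)C(C)(C)C | intermediate
25 | 3-benzyloxy-2-(methoxymethylidene)-6-(5,7,3',4'-tetra-O-benzyl-3-O-TBS-epicatechin-4β-yl)-5-(triisopropylsilyloxy)cyclohexa-3,5-dien-1-one, the methoxy-o-quinone methide (alkene geometry open; not isolated) | COC=C1C(OCc9ccccc9)=CC(O[Si](C(C)C)(C(C)C)C(C)C)=C(C1=O)[C@H]1c2c(OCc9ccccc9)cc(OCc9ccccc9)cc2O[C@H](c2ccc(OCc9ccccc9)c(OCc9ccccc9)c2)[C@@H]1O[Si](C)(C)C(C)(C)C | intermediate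
26 | 5,7,3',4'-tetra-O-benzyl-3-O-TBS-epicatechin-(4β→8)-[5,3',4'-tri-O-benzyl-4-methoxy-7-O-TIPS-epicatechin 3-O-(3,4,5-tri-O-benzylgallate)]; lower unit 2α-aryl, 3α-acyloxy, C4 as epimer mixture | O=C(O[C@@H]1C(OC)c2c(OCc9ccccc9)cc(O[Si](C(C)C)(C(C)C)C(C)C)c([C@H]3c4c(OCc9ccccc9)cc(OCc9ccccc9)cc4O[C@H](c4ccc(OCc9ccccc9)c(OCc9ccccc9)c4)[C@@H]3O[Si](C)(C)C(C)(C)C)c2O[C@@H]1c1ccc(OCc9ccccc9)c(OCc9ccccc9)c1)c1cc(OCc9ccccc9)c(OCc9ccccc9)c(OCc9ccccc9)c1 | intermediate
27 | (+)-catechin | O[C@H]1Cc2c(O)cc(O)cc2O[C@@H]1c1ccc(O)c(O)c1 | starting material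
28 | 5,7,3',4'-tetra-O-benzyl-(+)-catechin | O[C@H]1Cc2c(OCc9ccccc9)cc(OCc9ccccc9)cc2O[C@@H]1c1ccc(OCc9ccccc9)c(OCc9ccccc9)c1 | intermediate
29 | 3,5,7,3',4'-penta-O-benzyl-(+)-catechin | C(c9ccccc9)O[C@H]1Cc2c(OCc9ccccc9)cc(OCc9ccccc9)cc2O[C@@H]1c1ccc(OCc9ccccc9)c(OCc9ccccc9)c1 | intermediate
30 | 5,7,3',4'-tetra-O-benzyl-3-O-TBS-epicatechin-(4β→8)-[5,3',4'-tri-O-benzyl-7-O-TIPS-epicatechin 3-O-(tri-O-benzylgallate)]-(4β→8)-penta-O-benzylcatechin | O=C(O[C@@H]1[C@@H](c2c(OCc9ccccc9)cc(OCc9ccccc9)c3c2O[C@H](c2ccc(OCc9ccccc9)c(OCc9ccccc9)c2)[C@@H](OCc9ccccc9)C3)c2c(OCc9ccccc9)cc(O[Si](C(C)C)(C(C)C)C(C)C)c([C@H]3c4c(OCc9ccccc9)cc(OCc9ccccc9)cc4O[C@H](c4ccc(OCc9ccccc9)c(OCc9ccccc9)c4)[C@@H]3O[Si](C)(C)C(C)(C)C)c2O[C@@H]1c1ccc(OCc9ccccc9)c(OCc9ccccc9)c1)c1cc(OCc9ccccc9)c(OCc9ccccc9)c(OCc9ccccc9)c1 | intermediate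
31 | 5,7,3',4'-tetra-O-benzylepicatechin-(4β→8)-[5,3',4'-tri-O-benzylepicatechin 3-O-(tri-O-benzylgallate)]-(4β→8)-penta-O-benzylcatechin (upper 3-OH and middle 7-OH free) | O=C(O[C@@H]1[C@@H](c2c(OCc9ccccc9)cc(OCc9ccccc9)c3c2O[C@H](c2ccc(OCc9ccccc9)c(OCc9ccccc9)c2)[C@@H](OCc9ccccc9)C3)c2c(OCc9ccccc9)cc(O)c([C@H]3c4c(OCc9ccccc9)cc(OCc9ccccc9)cc4O[C@H](c4ccc(OCc9ccccc9)c(OCc9ccccc9)c4)[C@@H]3O)c2O[C@@H]1c1ccc(OCc9ccccc9)c(OCc9ccccc9)c1)c1cc(OCc9ccccc9)c(OCc9ccccc9)c(OCc9ccccc9)c1 | intermediate
32 | 5,7,3',4'-tetra-O-benzylepicatechin-(4β→8)-[5,7,3',4'-tetra-O-benzylepicatechin 3-O-(tri-O-benzylgallate)]-(4β→8)-penta-O-benzylcatechin (upper 3-OH free) | O=C(O[C@@H]1[C@@H](c2c(OCc9ccccc9)cc(OCc9ccccc9)c3c2O[C@H](c2ccc(OCc9ccccc9)c(OCc9ccccc9)c2)[C@@H](OCc9ccccc9)C3)c2c(OCc9ccccc9)cc(OCc9ccccc9)c([C@H]3c4c(OCc9ccccc9)cc(OCc9ccccc9)cc4O[C@H](c4ccc(OCc9ccccc9)c(OCc9ccccc9)c4)[C@@H]3O)c2O[C@@H]1c1ccc(OCc9ccccc9)c(OCc9ccccc9)c1)c1cc(OCc9ccccc9)c(OCc9ccccc9)c(OCc9ccccc9)c1 | intermediate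
33 | nonadeca-O-benzyl ether of 34: [tetra-O-benzylepicatechin 3-O-(tri-O-benzylgallate)]-(4β→8)-[tetra-O-benzylepicatechin 3-O-(tri-O-benzylgallate)]-(4β→8)-penta-O-benzylcatechin | O=C(O[C@@H]1[C@@H](c2c(OCc9ccccc9)cc(OCc9ccccc9)c3c2O[C@H](c2ccc(OCc9ccccc9)c(OCc9ccccc9)c2)[C@@H](OCc9ccccc9)C3)c2c(OCc9ccccc9)cc(OCc9ccccc9)c([C@H]3c4c(OCc9ccccc9)cc(OCc9ccccc9)cc4O[C@H](c4ccc(OCc9ccccc9)c(OCc9ccccc9)c4)[C@@H]3OC(=O)c3cc(OCc9ccccc9)c(OCc9ccccc9)c(OCc9ccccc9)c3)c2O[C@@H]1c1ccc(OCc9ccccc9)c(OCc9ccccc9)c1)c1cc(OCc9ccccc9)c(OCc9ccccc9)c(OCc9ccccc9)c1 | intermediate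
34 | epicatechin 3-O-gallate-(4β→8)-epicatechin 3-O-gallate-(4β→8)-catechin (CNP0269915.2) | O=C(O[C@@H]1[C@@H](c2c(O)cc(O)c3c2O[C@H](c2ccc(O)c(O)c2)[C@@H](O)C3)c2c(O)cc(O)c([C@H]3c4c(O)cc(O)cc4O[C@H](c4ccc(O)c(O)c4)[C@@H]3OC(=O)c3cc(O)c(O)c(O)c3)c2O[C@@H]1c1ccc(O)c(O)c1)c1cc(O)c(O)c(O)c1 | target

## Step count and least certain steps

Total: 22 steps. Longest linear sequence: 14 steps (1, 2, 3, 5, 6, 7, 11, 12, 15, 18, 19, 20, 21, 22).

**Step 15 (proposed new method).**
- Most likely failure: poor facial discrimination at the alkene. The first C–C bond forms at C4, away from the upper unit, so the chiral acid carries most of the control and a mixture of ring C diastereomers may result.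
- Second: slow reaction, because the quinone methide is stabilised by two ring oxygens and the enol ester is a modest nucleophile. Acyl transfer from the enol ester to the phenol may then compete.
- Third: reversed orientation if the acyloxy donor outweighs the aryl donor.
- Fallback (known chemistry): it sets out from 3 and 29 and comes back at 33, and it gives up the ring construction and with it the built‑in 4→8 assignment. TMSOTf coupling of 3 with excess 29 should give tetra‑O‑benzylepicatechin‑(4β→8)‑penta‑O‑benzylcatechin F1. A second coupling of F1 with 3 should give the trimer diol tetra‑O‑benzylepicatechin‑(4β→8)‑tetra‑O‑benzylepicatechin‑(4β→8)‑penta‑O‑benzylcatechin F2, whose two hydroxyls are esterified with 22 (DCC, DMAP) to reach 33.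

**Step 11 (key step).**
- Most likely failure: slow ring opening of 14, because the 3‑alkoxy group makes the cyclobutenone a stabilised vinylogous ester. At the higher temperature then needed, the siloxyalkyne can rearrange to a silylketene or ketene 15 can dimerise. The cascade may also stop at 16.
- Fallback: it sets out from 10 and comes back at 18, and generates 15 without heat. Ethyl (E)‑3‑(benzyloxy)but‑2‑enoate F3 (benzyl alcohol added to ethyl but‑2‑ynoate, PMe3 catalyst) is saponified with LiOH to (E)‑3‑(benzyloxy)but‑2‑enoic acid F4 and converted with oxalyl chloride into (E)‑3‑(benzyloxy)but‑2‑enoyl chloride F5. Et3N removes HCl from F5 in a 1,4 sense at 0 °C in the presence of 10. The [2+2] gives 16, and gentle warming completes the electrocyclic steps to 18.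

**Step 7.**
- Most likely failure: deprotonation at C4–H, which is both propargylic and benzylic, by the alkoxide and amide bases present during the slow oxidation. This would cause allene formation or loss of the 4β configuration. Silylation on carbon to a silylketene is a second risk.
- Fallback: it sets out from 4 and comes back at 10, and avoids the acetylide altogether. Mukaiyama‑type addition of 1‑ethoxy‑1‑(trimethylsilyloxy)ethene to the C4 cation of 4 (BF3·OEt2) should give ethyl 2‑(5,7,3',4'‑tetra‑O‑benzyl‑3‑O‑TBS‑epicatechin‑4β‑yl)acetate F6. Double α‑bromination (LiN(SiMe3)2, BrCCl2CCl2Br) gives the α,α‑dibromo ester F7. Two bromine–lithium exchanges with t‑BuLi turn F7, through the ester dianion, into ynolate 9, which is silylated as in step 7.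

**Step 18.**
- Most likely failure: reversible acid cleavage of the existing U–M bond under the silyl triflate, which would scramble the units. Some attack at C6 of the catechin is also possible.
- Fallback: it sets out from 26 and comes back at 30, and changes the mode of activation. Exchange of the C4 methoxy group for a thioether (2‑mercaptobenzothiazole, BF3·OEt2, −78 °C) gives the 4β‑(benzothiazol‑2‑ylthio) analogue of 26, F8. F8 is coupled with 29 under thiophilic, non‑protic activation by AgBF4 in THF at 0 °C.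

## Further compounds

F1 | step 15 | 5,7,3',4'-tetra-O-benzylepicatechin-(4β→8)-3,5,7,3',4'-penta-O-benzylcatechin | O[C@@H]1[C@@H](c2c(OCc9ccccc9)cc(OCc9ccccc9)c3c2O[C@H](c2ccc(OCc9ccccc9)c(OCc9ccccc9)c2)[C@@H](OCc9ccccc9)C3)c2c(OCc9ccccc9)cc(OCc9ccccc9)cc2O[C@@H]1c1ccc(OCc9ccccc9)c(OCc9ccccc9)c1
F2 | step 15 | 5,7,3',4'-tetra-O-benzylepicatechin-(4β→8)-5,7,3',4'-tetra-O-benzylepicatechin-(4β→8)-3,5,7,3',4'-penta-O-benzylcatechin | O[C@@H]1[C@@H](c2c(OCc9ccccc9)cc(OCc9ccccc9)c3c2O[C@H](c2ccc(OCc9ccccc9)c(OCc9ccccc9)c2)[C@@H](OCc9ccccc9)C3)c2c(OCc9ccccc9)cc(OCc9ccccc9)c([C@H]3c4c(OCc9ccccc9)cc(OCc9ccccc9)cc4O[C@H](c4ccc(OCc9ccccc9)c(OCc9ccccc9)c4)[C@@H]3O)c2O[C@@H]1c1ccc(OCc9ccccc9)c(OCc9ccccc9)c1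
F3 | step 11 | ethyl (E)-3-(benzyloxy)but-2-enoate | CCOC(=O)/C=C(\C)OCc1ccccc1
F4 | step 11 | (E)-3-(benzyloxy)but-2-enoic acid | OC(=O)/C=C(\C)OCc1ccccc1
F5 | step 11 | (E)-3-(benzyloxy)but-2-enoyl chloride | ClC(=O)/C=C(\C)OCc1ccccc1
F6 | step 7 | ethyl 2-(5,7,3',4'-tetra-O-benzyl-3-O-TBS-epicatechin-4β-yl)acetate | CCOC(=O)C[C@H]1c2c(OCc9ccccc9)cc(OCc9ccccc9)cc2O[C@H](c2ccc(OCc9ccccc9)c(OCc9ccccc9)c2)[C@@H]1O[Si](C)(C)C(C)(C)C
F7 | step 7 | ethyl 2,2-dibromo-2-(5,7,3',4'-tetra-O-benzyl-3-O-TBS-epicatechin-4β-yl)acetate | CCOC(=O)C(Br)(Br)[C@H]1c2c(OCc9ccccc9)cc(OCc9ccccc9)cc2O[C@H](c2ccc(OCc9ccccc9)c(OCc9ccccc9)c2)[C@@H]1O[Si](C)(C)C(C)(C)C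
F8 | step 18 | 5,7,3',4'-tetra-O-benzyl-3-O-TBS-epicatechin-(4β→8)-[4β-(benzothiazol-2-ylthio)-5,3',4'-tri-O-benzyl-7-O-TIPS-epicatechin 3-O-(tri-O-benzylgallate)] | O=C(O[C@@H]1[C@@H](Sc5nc6ccccc6s5)c2c(OCc9ccccc9)cc(O[Si](C(C)C)(C(C)C)C(C)C)c([C@H]3c4c(OCc9ccccc9)cc(OCc9ccccc9)cc4O[C@H](c4ccc(OCc9ccccc9)c(OCc9ccccc9)c4)[C@@H]3O[Si](C)(C)C(C)(C)C)c2O[C@@H]1c1ccc(OCc9ccccc9)c(OCc9ccccc9)c1)c1cc(OCc9ccccc9)c(OCc9ccccc9)c(OCc9ccccc9)c1
A1 | alternative 1 | 2-substituted phloroglucinol: ring A of U formed on the open-chain upper unit (C4 carries the protected epicatechin-8-yl group, C3 a TBS ether, C2 a TES ether) | Oc1cc(O)c([C@H](c2c(OCc9ccccc9)cc(OCc9ccccc9)c3c2O[C@H](c2ccc(OCc9ccccc9)c(OCc9ccccc9)c2)[C@H](O[Si](C)(C)C(C)(C)C)C3)[C@@H](O[Si](C)(C)C(C)(C)C)[C@@H](O[Si](CC)(CC)CC)c2ccc(OCc9ccccc9)c(OCc9ccccc9)c2)c(O)c1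
A2 | alternative 2 | perbenzylated epicatechin 3-O-gallate-(4β→8)-catechin | O=C(O[C@@H]1[C@@H](c2c(OCc9ccccc9)cc(OCc9ccccc9)c3c2O[C@H](c2ccc(OCc9ccccc9)c(OCc9ccccc9)c2)[C@@H](OCc9ccccc9)C3)c2c(OCc9ccccc9)cc(OCc9ccccc9)cc2O[C@@H]1c1ccc(OCc9ccccc9)c(OCc9ccccc9)c1)c1cc(OCc9ccccc9)c(OCc9ccccc9)c(OCc9ccccc9)c1
A3 | alternative 3 | protected 4-(epicatechin-8-yl)flav-2-ene | C1(c3ccc(OCc9ccccc9)c(OCc9ccccc9)c3)=C[C@@H](c4c(OCc9ccccc9)cc(OCc9ccccc9)c5c4O[C@H](c4ccc(OCc9ccccc9)c(OCc9ccccc9)c4)[C@H](O[Si](C)(C)C(C)(C)C)C5)c2c(OCc9ccccc9)cc(OCc9ccccc9)cc2O1
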